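Teferin is cut at its seven-membered ring (daucane numbering). The four-carbon unit C7–C6–C5–C1 already sits on the five-membered ring as a 2-vinylcyclopentenone and is joined to the three-carbon unit C8–C9–C10 of a vinyl diazo ester. One rhodium-carbenoid operation (cyclopropanation of the vinyl group, then Cope rearrangement of the cis-divinylcyclopropane) makes C7–C8 and C1–C10, closes the cycloheptadiene and creates the methyl-bearing quaternary ring-fusion carbon C1 in absolute form. The precursor is achiral 3-methyl-2-vinylcyclopent-2-enone. Its ketone (C4) later carries the isopropyl carbinol, the new C5=C6 bond takes the ring-fusion hydrogen and the ester oxygen, and the C8 ester becomes the C8 methyl.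

Key step: step 5

Numbering: daucane numbering is used for all bicyclic compounds (C1 methyl-bearing ring-fusion carbon, C2/C3 ring CH2, C4 carbinol or ketone carbon, C5 ring-fusion CH, C6 to C10 the other seven-ring carbons, C8 bearing the ester or methyl); β is the face of the C1 methyl, α the opposite face.

Assumption: Rh2(S-DOSP)4 is taken to deliver donor/acceptor carbenoids to the Si face of the substituted carbon of a terminal alkene, as in its styrene cyclopropanations, so the Si-face attack on C6 that leads to (R)-C1 calls for Rh2(S-DOSP)4; the cis or trans relation of C4–OH and the C1 methyl in 10 (NOE) would expose a reversed sense, and then only the catalyst antipode changes.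

Step 1
Reactants: 1 2-bromo-3-methylcyclopent-2-en-1-one; 2 tributyl(vinyl)stannane
Product: 3 3-methyl-2-vinylcyclopent-2-en-1-one
Conditions: Pd(PPh3)4 (5 mol %), CuI (10 mol %), DMF, 60 °C
Reagents that add atoms: none
Why: Stille coupling, in which zerovalent palladium inserts into the activated C–Br bond of the α-bromoenone and copper-assisted transmetalation from tin and reductive elimination should give the cross-conjugated dienone, which is kept cold and used promptly because 2-vinyl enones slowly dimerise.

Step 2
Reactants: 4 methyl acetoacetate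
Product: 5 methyl 2-diazo-3-oxobutanoate
Conditions: 4-acetamidobenzenesulfonyl azide, Et3N, MeCN, 0 °C → rt
Reagents that add atoms: 4-acetamidobenzenesulfonyl azide, CC(=O)Nc1ccc(cc1)S(=O)(=O)N=[N+]=[N-]
Why: Regitz diazo transfer to the doubly activated methylene of a β-keto ester under amine base is the standard entry to 2-diazo-3-oxo esters.

Step 3
Reactants: 5 methyl 2-diazo-3-oxobutanoate
Product: 6 methyl 2-diazo-3-hydroxybutanoate (racemic)
Conditions: NaBH4, MeOH, 0 °C
Reagents that add atoms: none
Why: Borohydride reduces the ketone chemoselectively because the ester-stabilised diazo group is inert to NaBH4 at 0 °C, and the new carbinol centre is destroyed in the next step.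

Step 4
Reactants: 6 methyl 2-diazo-3-hydroxybutanoate
Product: 7 methyl 2-diazobut-3-enoate
Conditions: POCl3, Et3N, CH2Cl2, 0 °C → rt; used at once as a cold hexanes solution
Reagents that add atoms: none
Why: Dehydration through the dichlorophosphate and amine-induced β-elimination gives the vinyl diazo ester, which is used immediately because it cyclises slowly to a pyrazole on standing.

Step 5
Reactants: 3 3-methyl-2-vinylcyclopent-2-en-1-one; 7 methyl 2-diazobut-3-enoate
Product: 9 methyl (8aR)-8a-methyl-3-oxo-1,2,3,5,8,8a-hexahydroazulene-6-carboxylate, via cis-divinylcyclopropane 8 (not isolated)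
Conditions: Rh2(S-DOSP)4 (1 mol %), 3 (2 equiv), 7 added over 2 h, hexanes–PhCF3 (9:1), −40 °C → rt; then toluene, 70 °C until 8 is consumed
Reagents that add atoms: none
Why: The diazo ester loses N2 at divalent rhodium to give a donor/acceptor vinylcarbenoid, which is attacked by the terminal CH2 (C7) of the only accessible alkene of 3 and closes the three-membered ring C6–C7–C8 in a concerted, asynchronous carbene transfer that places the cyclopentenyl group cis to the carbenoid vinyl group. The resulting cis-divinylcyclopropane 8 then undergoes a boat-shaped [3,3]-sigmatropic (Cope) shift that breaks C6–C8 and joins C10 to C1, so the seven-membered ring is closed by a strain-driven pericyclic C–C bond formation and not by a polar cyclisation. The closest known reaction type is the tandem cyclopropanation/Cope rearrangement of rhodium vinylcarbenoids with 1,3-dienes (formal [4+3] cycloaddition), including cases that create a quaternary carbon at the diene terminus. C1 is the only stereocentre that survives: the chiral carboxylate ligands of Rh2(S-DOSP)4 fix C6 and C8 of 8, and the boat geometry passes this information suprafacially to C1 while C6 and C8 become sp2. The step needs site selectivity for the vinyl group over the ring alkene, secured because that alkene is tetrasubstituted and electron-poor, and chemoselectivity against the ketone oxygen and against self-reaction of 7, secured by slow addition of 7 to excess 3 at low temperature in a hydrocarbon medium. Because the C1 methyl points into the boat, warming is planned to complete the rearrangement, which is pulled forward by conjugation of the new C5=C6 bond with the C4 ketone.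

Step 6
Reactants: 9 methyl (8aR)-8a-methyl-3-oxo-1,2,3,5,8,8a-hexahydroazulene-6-carboxylate
Product: 10 methyl (3S,8aR)-3-hydroxy-8a-methyl-1,2,3,5,8,8a-hexahydroazulene-6-carboxylate (4β-OH, cis to the C1 methyl)
Conditions: (R)-2-methyl-CBS-oxazaborolidine (0.2 equiv), catecholborane (1.5 equiv), toluene, −78 °C
Reagents that add atoms: none
Why: CBS reduction, in which the oxazaborolidine binds the ketone with the fully substituted alkenyl carbon C5 as the large group and the (R)-catalyst passes hydride to the α face that the angular methyl also leaves open, so catalyst and substrate control should combine to give the 4β-alcohol (C4 S) by 1,2-reduction, while any enantiomer of 9 is turned into a separable diastereomer.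

Step 7
Reactants: 10 methyl (3S,8aR)-3-hydroxy-8a-methyl-1,2,3,5,8,8a-hexahydroazulene-6-carboxylate
Product: 11 methyl (3S,8aR)-8a-methyl-3-(triethylsilyloxy)-1,2,3,5,8,8a-hexahydroazulene-6-carboxylate
Conditions: Et3SiCl, imidazole, CH2Cl2, 0 °C → rt
Reagents that add atoms: chlorotriethylsilane, CC[Si](CC)(CC)Cl
Why: Routine silylation of a secondary alcohol, with the triethylsilyl group chosen because it survives borane and hydride reagents yet can later be removed beside a tert-butyldimethylsilyl ether.

Step 8
Reactants: 11 methyl (3S,8aR)-8a-methyl-3-(triethylsilyloxy)-1,2,3,5,8,8a-hexahydroazulene-6-carboxylate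
Product: 13 methyl (3S,3aS,4S,8aR)-4-hydroxy-8a-methyl-3-(triethylsilyloxy)-1,2,3,3a,4,5,8,8a-octahydroazulene-6-carboxylate, via C6 alkylborane 12 (not isolated)
Conditions: BH3·THF (2 equiv), THF, 0 °C → rt; then NaBO3·4H2O, THF–H2O, rt
Reagents that add atoms: sodium perborate, [Na+].[O-]OB=O
Why: Hydroboration–oxidation, in which borane adds syn across the electron-rich trisubstituted C5=C6 bond from the α face, opposite to the β methyl on C1 and the β silyloxy group on C4, with boron on the less substituted C6 while the α-substituted enoate is deactivated, and oxidation with retention then sets 5α-H and 6α-OH, that is the trans ring fusion and the C6 carbinol of the target.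

Step 9
Reactants: 13 methyl (3S,3aS,4S,8aR)-4-hydroxy-8a-methyl-3-(triethylsilyloxy)-1,2,3,3a,4,5,8,8a-octahydroazulene-6-carboxylate
Product: 14 the 6α-tert-butyldimethylsilyl ether of 13 (4β-OTES; 5α-H; 6α-OTBS; C8 ester)
Conditions: tBuMe2SiOTf (1.5 equiv), 2,6-lutidine (3 equiv), CH2Cl2, −78 → 0 °C
Reagents that add atoms: tert-butyldimethylsilyl trifluoromethanesulfonate, CC(C)(C)[Si](C)(C)OS(=O)(=O)C(F)(F)F
Why: A silyl triflate with a hindered pyridine base silylates the crowded secondary C6 alcohol, and the robust TBS ether is a poor leaving group that shields C6–O through the hydride, oxidation and organocerium steps.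

Step 10
Reactants: 14 the 6α-tert-butyldimethylsilyl ether of 13
Product: 15 primary allylic alcohol (C8–CH2OH; C8=C9; 4β-OTES; 5α-H; 6α-OTBS)
Conditions: iBu2AlH (2.5 equiv), CH2Cl2, −78 °C; aqueous potassium sodium tartrate work-up
Reagents that add atoms: none
Why: iBu2AlH at low temperature reduces the conjugated methyl ester by 1,2-addition to the primary allylic alcohol without touching silyl ethers or the alkene.

Step 11
Reactants: 15 primary allylic alcohol (C8–CH2OH)
Product: 17 C8-methyl bis-silyl ether (C8–CH3; C8=C9; 4β-OTES; 5α-H; 6α-OTBS), via allylic mesylate 16 (not isolated)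
Conditions: MsCl (1.2 equiv), Et3N (1.5 equiv), THF, −40 °C; then LiEt3BH (3 equiv), −40 → 0 °C
Reagents that add atoms: none
Why: Sulfonylation of the primary allylic alcohol and direct SN2 displacement by hydride from LiEt3BH at the unhindered CH2 terminus should give the C8 methyl group with the C8=C9 bond left in place, the SN2' path being disfavoured at the ring carbon.

Step 12
Reactants: 17 C8-methyl bis-silyl ether
Product: 18 4β-alcohol (C4–OH β; 5α-H; 6α-OTBS; C8–CH3; C8=C9)
Conditions: PPTS (0.1 equiv), MeOH–CH2Cl2 (1:1), 0 °C → rt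
Reagents that add atoms: none
Why: Mild acid-catalysed methanolysis removes the triethylsilyl ether, which is far more labile than the hindered secondary TBS ether, and frees only the C4 hydroxyl.

Step 13
Reactants: 18 4β-alcohol
Product: 19 (3aS,4S,8aR)-4-(tert-butyldimethylsilyloxy)-6,8a-dimethyl-2,3a,4,5,8,8a-hexahydroazulen-3(1H)-one (C4 ketone)
Conditions: Dess–Martin periodinane (1.3 equiv), NaHCO3, CH2Cl2, 0 °C → rt
Reagents that add atoms: none
Why: Dess–Martin oxidation under bicarbonate buffer gives the ketone under non-basic conditions, so the enolisable C5–H next to the β-silyloxy carbon C6 is neither epimerised nor eliminated.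

Step 14
Reactants: 19 (3aS,4S,8aR)-4-(tert-butyldimethylsilyloxy)-6,8a-dimethyl-2,3a,4,5,8,8a-hexahydroazulen-3(1H)-one
Product: 20 (3R,3aS,4S,8aR)-4-(tert-butyldimethylsilyloxy)-6,8a-dimethyl-3-(propan-2-yl)-1,2,3,3a,4,5,8,8a-octahydroazulen-3-ol
Conditions: CeCl3 (anhydrous, 3 equiv), iPrMgCl (3 equiv), THF, −78 °C, 1 h (forms iPrCeCl2); then 19, −78 → −40 °C; aqueous NH4Cl
Reagents that add atoms: isopropylmagnesium chloride, CC(C)[Mg]Cl
Why: Organocerium 1,2-addition, in which the weakly basic, oxophilic isopropylcerium reagent adds to the hindered enolisable ketone without enolisation, β-elimination of the C6 silyloxy group or hydride transfer, and approaches C4 from the α face, anti to the pseudo-axial C1 methyl that lies 1,3 to the carbonyl, which sets the tertiary carbinol with 4β-OH (C4 R).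

Step 15
Reactants: 20 (3R,3aS,4S,8aR)-4-(tert-butyldimethylsilyloxy)-6,8a-dimethyl-3-(propan-2-yl)-1,2,3,3a,4,5,8,8a-octahydroazulen-3-ol
Product: 21 jaeschkeanadiol, (3R,3aS,4S,8aR)-6,8a-dimethyl-3-(propan-2-yl)-1,2,3,3a,4,5,8,8a-octahydroazulene-3,4-diol
Conditions: Bu4NF (3 equiv), THF, rt → 45 °C
Reagents that add atoms: none
Why: Fluoride cleaves the Si–O bond of the TBS ether and leaves the tertiary alcohol and the trisubstituted alkene untouched.

Step 16
Reactants: 22 vanillic acid
Product: 23 3-methoxy-4-(pivaloyloxy)benzoic acid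
Conditions: pivaloyl chloride (1.1 equiv), NaOH (2.2 equiv), H2O–THF, 0 °C; then HCl to pH 2
Reagents that add atoms: pivaloyl chloride, CC(C)(C)C(=O)Cl
Why: Schotten–Baumann acylation of the phenoxide in aqueous base protects the phenol as a pivalate, any mixed anhydride at the carboxylate being hydrolysed under the same conditions before acidification.

Step 17
Reactants: 21 jaeschkeanadiol; 23 3-methoxy-4-(pivaloyloxy)benzoic acid
Product: 24 (3R,3aS,4S,8aR)-3-hydroxy-6,8a-dimethyl-3-(propan-2-yl)-1,2,3,3a,4,5,8,8a-octahydroazulen-4-yl 3-methoxy-4-(pivaloyloxy)benzoate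
Conditions: DCC (1.5 equiv), DMAP (0.3 equiv), CH2Cl2, 0 °C → rt
Reagents that add atoms: none
Why: Steglich esterification acylates only the secondary C6 hydroxyl because the tertiary C4 hydroxyl is inert to the acylpyridinium intermediate, and the pivalate on the phenol prevents self-condensation of the acid.

Step 18
Reactants: 24 (3R,3aS,4S,8aR)-3-hydroxy-6,8a-dimethyl-3-(propan-2-yl)-1,2,3,3a,4,5,8,8a-octahydroazulen-4-yl 3-methoxy-4-(pivaloyloxy)benzoate
Product: 25 teferin, (3R,3aS,4S,8aR)-3-hydroxy-6,8a-dimethyl-3-(propan-2-yl)-1,2,3,3a,4,5,8,8a-octahydroazulen-4-yl 4-hydroxy-3-methoxybenzoate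
Conditions: pyrrolidine (5 equiv), CH2Cl2, rt
Reagents that add atoms: none
Why: Aminolysis by pyrrolidine cleaves the electrophilic aryl pivalate selectively, because phenoxide is a far better leaving group than the hindered secondary alkoxide of the vanillate ester, and releases the free phenol of teferin.

Compound list
1 | 2-bromo-3-methylcyclopent-2-en-1-one (catalogue compound) | CC1=C(Br)C(=O)CC1 | starting material
2 | tributyl(vinyl)stannane | C=C[Sn](CCCC)(CCCC)CCCC | starting material
3 | 3-methyl-2-vinylcyclopent-2-en-1-one | CC1=C(C=C)C(=O)CC1 | intermediate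
4 | methyl acetoacetate | COC(=O)CC(C)=O | starting material
5 | methyl 2-diazo-3-oxobutanoate | COC(=O)C(=[N+]=[N-])C(C)=O | intermediate
6 | methyl 2-diazo-3-hydroxybutanoate (racemic) | COC(=O)C(=[N+]=[N-])C(C)O | intermediate
7 | methyl 2-diazobut-3-enoate | COC(=O)C(=[N+]=[N-])C=C | intermediate
8 | methyl (1S,2S)-2-(2-methyl-5-oxocyclopent-1-en-1-yl)-1-vinylcyclopropane-1-carboxylate (vinyl and cyclopentenyl groups cis) | COC(=O)[C@]1(C=C)C[C@H]1C1=C(C)CCC1=O | intermediate (not isolated)
9 | methyl (8aR)-8a-methyl-3-oxo-1,2,3,5,8,8a-hexahydroazulene-6-carboxylate (C4 ketone, C5=C6, C8=C9 ester) | O=C1CC[C@]2(C)CC=C(C(=O)OC)CC=C12 | intermediate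
10 | methyl (3S,8aR)-3-hydroxy-8a-methyl-1,2,3,5,8,8a-hexahydroazulene-6-carboxylate (4β-OH) | O[C@H]1CC[C@]2(C)CC=C(C(=O)OC)CC=C12 | intermediate
11 | methyl (3S,8aR)-8a-methyl-3-(triethylsilyloxy)-1,2,3,5,8,8a-hexahydroazulene-6-carboxylate | CC[Si](CC)(CC)O[C@H]1CC[C@]2(C)CC=C(C(=O)OC)CC=C12 | intermediate
12 | C6 alkylborane from 11 (6α-BH2, 5α-H, 4β-OTES) | B[C@H]1CC(C(=O)OC)=CC[C@@]2(C)CC[C@H](O[Si](CC)(CC)CC)[C@H]12 | intermediate (not isolated)
13 | methyl (3S,3aS,4S,8aR)-4-hydroxy-8a-methyl-3-(triethylsilyloxy)-1,2,3,3a,4,5,8,8a-octahydroazulene-6-carboxylate (4β-OTES, 5α-H, 6α-OH) | O[C@H]1CC(C(=O)OC)=CC[C@@]2(C)CC[C@H](O[Si](CC)(CC)CC)[C@H]12 | intermediate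
14 | 6α-tert-butyldimethylsilyl ether of 13 | CC(C)(C)[Si](C)(C)O[C@H]1CC(C(=O)OC)=CC[C@@]2(C)CC[C@H](O[Si](CC)(CC)CC)[C@H]12 | intermediate
15 | primary allylic alcohol (C8–CH2OH, C8=C9, 4β-OTES, 5α-H, 6α-OTBS) | CC(C)(C)[Si](C)(C)O[C@H]1CC(CO)=CC[C@@]2(C)CC[C@H](O[Si](CC)(CC)CC)[C@H]12 | intermediate
16 | methanesulfonate of 15 | CC(C)(C)[Si](C)(C)O[C@H]1CC(COS(C)(=O)=O)=CC[C@@]2(C)CC[C@H](O[Si](CC)(CC)CC)[C@H]12 | intermediate (not isolated)
17 | C8-methyl bis-silyl ether (C8–CH3, C8=C9, 4β-OTES, 5α-H, 6α-OTBS, 1β-CH3) | CC(C)(C)[Si](C)(C)O[C@H]1CC(C)=CC[C@@]2(C)CC[C@H](O[Si](CC)(CC)CC)[C@H]12 | intermediate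
18 | 4β-alcohol (C4–OH β, 5α-H, 6α-OTBS, C8–CH3, C8=C9) | CC(C)(C)[Si](C)(C)O[C@H]1CC(C)=CC[C@@]2(C)CC[C@H](O)[C@H]12 | intermediate
19 | (3aS,4S,8aR)-4-(tert-butyldimethylsilyloxy)-6,8a-dimethyl-2,3a,4,5,8,8a-hexahydroazulen-3(1H)-one | CC(C)(C)[Si](C)(C)O[C@H]1CC(C)=CC[C@@]2(C)CCC(=O)[C@H]12 | intermediate
20 | (3R,3aS,4S,8aR)-4-(tert-butyldimethylsilyloxy)-6,8a-dimethyl-3-(propan-2-yl)-1,2,3,3a,4,5,8,8a-octahydroazulen-3-ol | CC(C)(C)[Si](C)(C)O[C@H]1CC(C)=CC[C@@]2(C)CC[C@@](O)(C(C)C)[C@H]12 | intermediate
21 | jaeschkeanadiol, (3R,3aS,4S,8aR)-6,8a-dimethyl-3-(propan-2-yl)-1,2,3,3a,4,5,8,8a-octahydroazulene-3,4-diol | O[C@H]1CC(C)=CC[C@@]2(C)CC[C@@](O)(C(C)C)[C@H]12 | intermediate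
22 | vanillic acid | COc1cc(C(=O)O)ccc1O | starting material
23 | 3-methoxy-4-(pivaloyloxy)benzoic acid | COc1cc(C(=O)O)ccc1OC(=O)C(C)(C)C | intermediate
24 | teferin O-pivalate, (3R,3aS,4S,8aR)-3-hydroxy-6,8a-dimethyl-3-(propan-2-yl)-1,2,3,3a,4,5,8,8a-octahydroazulen-4-yl 3-methoxy-4-(pivaloyloxy)benzoate | COc1cc(C(=O)O[C@H]2CC(C)=CC[C@@]3(C)CC[C@@](O)(C(C)C)[C@H]23)ccc1OC(=O)C(C)(C)C | intermediate
25 | teferin | COc1cc(C(=O)O[C@H]2CC(C)=CC[C@@]3(C)CC[C@@](O)(C(C)C)[C@H]23)ccc1O | target

Total: 18 steps. Longest linear sequence: 16 steps (4 → 25; steps 2–15, 17 and 18).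

Steps most likely to fail

Step 5. The electrophilic carbenoid may be diverted by the enone oxygen of 3 (ylide and epoxide formation) or lost by cyclisation of 7 to a pyrazole before it meets the electron-poor diene, and the inward C1 methyl may slow the Cope step. Fallback: take the carbonyl out of play as an acetal. Diene 3 would be treated with 1,2-bis(trimethylsilyloxy)ethane and catalytic Me3SiOTf (CH2Cl2, −78 °C) to give 7-methyl-6-vinyl-1,4-dioxaspiro[4.4]non-6-ene F1, an electron-richer diene without a free carbonyl. The same Rh2(S-DOSP)4 reaction with 7 would pass through the acetal-bearing cis-divinylcyclopropane F2 to the ethylene acetal of 9 F3. PPTS in wet acetone would then return ketone 9, where the route is rejoined.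

Step 8. Borane may add too slowly to the crowded C5=C6 bond, so that reduction of the conjugated ester or attack from the β face competes and the C5/C6 relationship is eroded. Fallback: epoxidation and radical opening in place of hydroboration. From 11, mCPBA (NaHCO3, CH2Cl2, 0 °C) should epoxidise only the electron-rich C5=C6 bond from the α face to give the 5α,6α-epoxide F4. The trivalent titanium reagent Cp2TiCl (from Cp2TiCl2 and zinc dust) with 1,4-cyclohexadiene in THF would cleave the C5–O bond to the tertiary C5 radical. This radical should take up hydrogen from the α face, away from the C1 methyl and the C4 silyloxy group, while the C6–O bond stays intact, which gives 13 again.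

Step 14. The branched reagent may act as a base or hydride donor toward the hindered ketone instead of adding, and enolisation toward C5 would put the ring-fusion configuration and the C6 silyloxy group at risk. Fallback: a two-stage installation through an sp2 nucleophile. From 19, isopropenylcerium dichloride (isopropenylmagnesium bromide, CeCl3, THF, −78 °C), which is smaller and cannot transfer a β-hydride, should give the isopropenyl carbinol F5 by the same α-face attack. Hydrogenation with RhCl(PPh3)3 under H2 (1 atm, benzene) would saturate only the 1,1-disubstituted alkene and leave the trisubstituted C8=C9 bond, giving 20.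

Further compounds
F1 | step 5 | 7-methyl-6-vinyl-1,4-dioxaspiro[4.4]non-6-ene | CC1=C(C=C)C2(CC1)OCCO2
F2 | step 5 | cis-divinylcyclopropane from F1 (ethylene acetal of 8, same configuration, not isolated) | COC(=O)[C@]1(C=C)C[C@H]1C1=C(C)CCC12OCCO2
F3 | step 5 | ethylene acetal of 9 | C13(OCCO3)CC[C@]2(C)CC=C(C(=O)OC)CC=C12
F4 | step 8 | 5α,6α-epoxide of 11 | CC[Si](CC)(CC)O[C@H]1CC[C@]2(C)CC=C(C(=O)OC)C[C@@H]3O[C@]123
F5 | step 14 | isopropenyl carbinol from 19 (4β-OH, 4α-isopropenyl, 6α-OTBS) | CC(C)(C)[Si](C)(C)O[C@H]1CC(C)=CC[C@@]2(C)CC[C@@](O)(C(C)=C)[C@H]12
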